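## The problem

Lanaroflavone 17 is made of two apigenin-type flavones joined by a diaryl ether: unit 1 (benzo ring A, pyranone ring C, para-phenylene ring B; unprimed and primed positions) gives its C4' oxygen, and unit 2 (benzo ring D, pyranone ring E, 4-hydroxyphenyl ring F; doubly and triply primed positions) receives it at C8''. There is no stereocentre, so the task is one of regiochemistry and chemoselectivity: five phenolic hydroxyls, two 4-pyranones and one C–O–C link must be placed without long protecting-group sequences. The hardest bond is C8''–O, which lies between the C7'' oxygen and ring oxygen O1'' on an electron-rich ring and must be told apart from the similar C6''. Once O8'' is free, ring D is a hydroquinone that oxidises easily to a quinone. In addition, 5,7,8-oxygenated flavones can isomerise in hot strong acid, the pyranones open in hot strong alkali, and any alkynyl ketone or polyketone intermediate is a reactive acceptor. The enabling feature is ring A of unit 1, an unsubstituted phloroglucinol ring (oxygens on C5, C7, C8a) fused to ring C, so that the nine carbons C2, C3, C4, C4a, C5, C6, C7, C8 and C8a have the alternating oxidation pattern of an arylpropynoyl starter extended by three acetate units. Bonding C4a to C8a makes ring A and adding the C8a oxygen to C2 makes ring C; ring A is symmetrical, so either ortho hydroxyl gives the same flavone. Unit 2 is best bought: acacetin 1 already holds rings D, E and F with O4''' differentiated.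

## Retrosynthesis

**17 ⇒ 16.** The two O–CH3 bonds at O7'' and O4''' are cut last. The 4'''-methyl comes with 1, and the 7''-methyl is what distinguishes O7'' from O8'' and O5'' earlier on. Compound 16 differs from the target only by these two ethers. The forward step is an ether cleavage with BBr3 that must leave the diaryl ether and both pyranones alone.

**16 ⇒ 12.** Rings A and C of unit 1 are opened at C4a–C8a and O1–C2. The neighbouring cut, joining two finished flavones at the ether, would need a hindered 8-hydroxyflavone, a 4'-haloflavone and protection of most of the five hydroxyls. Building ring C by acyl transfer onto a preformed phloroglucinol ketone would need ring A protected and later freed. The folding route leaves ring A unprotected and uses its symmetry. Precursor 12 has neither ring: the chain is stored as a 4-hydroxy-2-pyranone bearing a 2-oxo-4-arylbut-3-ynyl side chain. The forward step asks for Claisen rather than aldol folding and for six-membered rather than five-membered O-closure. Both are secured by letting diethylamine add to the ynone in the flask to give enaminone 13 before Mg(OMe)2 opens the lactone to triketo ester 14 and closes ring A to 15, after which acid closes ring C.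

**12 ⇒ 11 ⇒ 6 + 10.** The C4 ketone is taken back to the carbinol 11, and the aryl–alkyne bond C1'–C2 is cut to aryl iodide 6 and terminal alkyne 10. The alternative, attaching the alkynyl carbonyl unit to the flavone first and then adding the dianion of 7, would put a strong base on the advanced intermediate with its acidic phenol and electrophilic pyranone. The alcohol level is used because terminal ynones couple poorly. Fragment 6 holds all of unit 2 and ring B; 10 holds the masked triketide. The forward steps are a Sonogashira coupling (Pd(PPh3)2Cl2, CuI) near room temperature that tolerates three free hydroxyls, and an oxidation selective for the propargylic alcohol.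

**10 ⇒ 7 + 8.** The bond between the side-chain CH2 (the methyl of triacetic acid lactone 7) and the carbinol carbon is cut, giving 7 and silyl-protected propynal 8, both commercial. The forward reaction is a lateral aldol addition of the dianion of 7, 1,2 to the ynal, followed by C–Si cleavage. The new stereocentre is irrelevant.

**6 ⇒ 4 + 5.** The ether is cut on the ring B side (C4'–O), giving phenol 4 and the symmetrical 1,4-diiodobenzene 5. Cutting at C8''–O would need an 8-haloflavone and a 4-iodophenol that would couple with itself. A Chan–Lam coupling of an arylboronic acid with Cu(OAc)2 in air (divalent copper) was set aside because ring D of 4 is a hydroquinone. The forward step must arylate the hindered 8-oxygen once, without an oxidant, leaving the chelated 5-OH and the second iodide.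

**4 ⇒ 2 ⇒ 1.** The C8''–O bond is cut, then the 7''-O–CH3 bond. The 5-hydroxyl of 2 directs K2S2O8 oxidation to its para position C8, which is the 5'',8'' relationship the target needs. Methylation of 1 at the unchelated 7-OH gives 2. Acacetin 1 is commercial.

## Roads not taken

**Alternative 1:** The cut is through ring B (C2'–C3' and C4'–C5'). In the forward direction methyl coumalate A1 and the aryl ethynyl ether A2 undergo a (4+2) cycloaddition and lose the lactone bridge as gas, giving benzoate A3 with the aryloxy group para to the ester.
- Merits: the polarisation of both partners fixes the para relationship, no metal is needed, and the ether oxygen arrives on A2, so no hindered phenol has to be arylated.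
- Weak points: it constructs the one ring of the target that has no functionality and can be bought as 5. After A3, ring D must still be C-acylated, rings E and F built, and rings A and C made from the ester. A2 is labile, and six methyl ethers must be cleaved at the end.
- Comparison: it is better than the chosen plan in avoiding both the K2S2O8 oxidation and the arylation of oxidation-prone 4. Against that, the chosen plan buys rings D, E and F in 1 and its ring-forming step makes two functional rings, so it is several steps shorter.

**Alternative 2:** The cut is through ring D (C4a''–C8a'', C5''–C6'', C8''–C8a''). Heating the racemic cyclobutenone A4 with ethoxyacetylene A5 gives, by ring opening, (2+2) addition and six-electron electrocyclisation, phenol A6.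
- Merits: ring D is made with the aryloxy group at C8'' and a single free hydroxyl at C8a'', so the C8''–O bond is never made by coupling.
- Weak points: A4 is a sensitive multistep intermediate and the two ethoxy groups of A6 are not differentiated. After A6, acylation at C4a'', rings E and F, and rings A and C all remain.
- Comparison: in regiochemical certainty for ring D this road is superior to the oxidation/arylation sequence. The chosen plan sets against this its brevity and the established site selectivity of 5-hydroxyflavones toward para oxidation and 8-O-functionalisation.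

**Alternative 3:** The cut is through ring E (C4a''–C4'', C4''–C3'', O1''–C2''). PdCl2(PPh3)2-catalysed carbonylative coupling of iodophenol A7 with 4-ethynylanisole A8 under CO in the presence of Et2NH gives flavone A9.
- Merits: this is a known reaction class, which is a real advantage over the chosen key step, and the amine guarantees six-membered closure. A9 already contains rings B, D, E and F and an ester handle.
- Weak points: A7 is a pentasubstituted benzene whose iodide is flanked by OH and OMe, A7 itself needs the diaryl ether and a regioselective iodination, and a toxic gas under pressure is required. Rings A and C would still have to be built from the ester by a classical sequence.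
- Comparison: the chosen plan sets against this that only one ring-forming event is needed on material that comes from 1, that it borrows the amine control of this road, and that it has a classical fallback.

Key step: step 7

Remark on the chemistry: 9, 10 and 11 are handled as racemates, because their only stereocentre (the carbinol carbon) becomes the C4 carbonyl in step 6, and the target has no stereocentre.

## Route

Step 1
Reactants: 1 acacetin
Product: 2 5-hydroxy-7-methoxy-2-(4-methoxyphenyl)chromen-4-one
Conditions: MeI (1.2 equiv), K2CO3, acetone, reflux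
Reagents that add atoms: iodomethane, CI
Why: Williamson O-methylation; the 7-OH is the acidic, unchelated hydroxyl, while the 5-OH is hydrogen-bonded to the C4 carbonyl and should stay free with about one equivalent of MeI.

Step 2
Reactants: 2 5-hydroxy-7-methoxy-2-(4-methoxyphenyl)chromen-4-one
Product: 4 5,8-dihydroxy-7-methoxy-2-(4-methoxyphenyl)chromen-4-one, via potassium flavon-8-yl sulfate 3 (not isolated)
Conditions: K2S2O8, aq. KOH, pyridine, 0 °C → rt; then conc. HCl, 90 °C, argon
Reagents that add atoms: potassium persulfate, [K+].[K+].[O-]S(=O)(=O)OOS(=O)(=O)[O-]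
Why: Elbs persulfate oxidation; the 5-phenoxide attacks a peroxide oxygen through its para carbon C8 to give aryl sulfate 3, and acid hydrolysis frees the 8-OH. This is the classical entry to 5,8-dihydroxy-7-methoxyflavones, and unreacted 2 can be recovered and recycled.

Step 3
Reactants: 4 5,8-dihydroxy-7-methoxy-2-(4-methoxyphenyl)chromen-4-one; 5 1,4-diiodobenzene
Product: 6 5-hydroxy-8-(4-iodophenoxy)-7-methoxy-2-(4-methoxyphenyl)chromen-4-one
Conditions: 5 (4 equiv), CuI (20 mol%), picolinic acid (40 mol%), K3PO4, DMSO, 90 °C, argon
Reagents that add atoms: none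
Why: Ullmann-type CuI-catalysed diaryl ether synthesis under conditions developed for di-ortho-substituted phenols. The 8-phenoxide is the nucleophilic one because the 5-oxygen is chelated to the C4 carbonyl, and excess 5 suppresses a second coupling. With CuI (monovalent copper) under argon no oxidant is present, so the hydroquinone ring of 4 should survive.

Step 4
Reactants: 7 triacetic acid lactone; 8 3-(trimethylsilyl)prop-2-ynal
Product: 10 rac-4-hydroxy-6-(2-hydroxybut-3-ynyl)pyran-2-one, via silylated aldol adduct 9 (not isolated)
Conditions: LiN(iPr)2 (LDA, 2.3 equiv), THF, −78 °C; 8, −78 → −40 °C; then MeOH, K2CO3, rt; aq. HCl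
Reagents that add atoms: none
Why: Lateral aldol addition of the dianion of 7 (O-4 and the C6 methyl deprotonated), which should add 1,2 to the ynal; basic methanol then cleaves the alkynyl C–Si bond. The carbinol centre forms without control as a racemate and is removed in step 6.

Step 5
Reactants: 6 5-hydroxy-8-(4-iodophenoxy)-7-methoxy-2-(4-methoxyphenyl)chromen-4-one; 10 rac-4-hydroxy-6-(2-hydroxybut-3-ynyl)pyran-2-one
Product: 11 rac-4-hydroxy-6-[2-hydroxy-4-(4-{[5-hydroxy-7-methoxy-2-(4-methoxyphenyl)-4-oxochromen-8-yl]oxy}phenyl)but-3-ynyl]pyran-2-one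
Conditions: Pd(PPh3)2Cl2 (5 mol%), CuI (10 mol%), Et3N, DMF, rt → 40 °C, argon
Reagents that add atoms: none
Why: Sonogashira coupling of an aryl iodide with a terminal propargylic alcohol, which tolerates the free phenol, the enolic pyranone and the secondary alcohol. The temperature is kept low so that the β-hydroxy group is not eliminated.

Step 6
Reactants: 11 rac-4-hydroxy-6-[2-hydroxy-4-(4-{[5-hydroxy-7-methoxy-2-(4-methoxyphenyl)-4-oxochromen-8-yl]oxy}phenyl)but-3-ynyl]pyran-2-one
Product: 12 4-hydroxy-6-[4-(4-{[5-hydroxy-7-methoxy-2-(4-methoxyphenyl)-4-oxochromen-8-yl]oxy}phenyl)-2-oxobut-3-ynyl]pyran-2-one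
Conditions: MnO2 (activated, 20 equiv), THF, rt
Reagents that add atoms: none
Why: MnO2 oxidation, selective for propargylic alcohols; unlike hypervalent iodine oxidants it should not touch the para-aryloxy phenol of ring D or the activated methylene. Ynone 12 is taken on without storage.

Step 7
Reactants: 12 4-hydroxy-6-[4-(4-{[5-hydroxy-7-methoxy-2-(4-methoxyphenyl)-4-oxochromen-8-yl]oxy}phenyl)-2-oxobut-3-ynyl]pyran-2-one
Product: 16 lanaroflavone 7'',4'''-dimethyl ether, via enaminone pyranone 13 (not isolated), via enaminone triketo ester 14 (not isolated), via trihydroxyphenyl enaminone 15 (not isolated)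
Conditions: Et2NH (5 equiv), MeOH, rt; Mg(OMe)2 (8 equiv), MeOH, 65 °C; then 2 M HCl, 50 °C
Reagents that add atoms: diethylamine, CCNCC; magnesium methoxide, CO[Mg]OC
Why: Proposed new method: Diethylamine first adds to the ynone of 12 (aza-Michael) to give enaminone 13, so that no free alkyne acceptor remains when the base is added. Mg(OMe)2 then opens the lactone at its carbonyl to the magnesium-chelated methyl 3,5,7-trioxo ester 14, whose C6 methylene (future C4a) attacks the ester carbon (future C8a) in a 6-exo-trig Claisen (Dieckmann-type) closure; loss of methanol and enolisation give the 2,4,6-trihydroxyphenyl enaminone 15 and ring A. On acidification an ortho hydroxyl of 15 adds to the amine-bearing β-carbon and diethylamine leaves (6-endo-trig addition–elimination), forming O1–C2 and ring C of 16, so the diethylamino group is carried only by 13, 14 and 15, the methoxy group only by 14, and 16 is an isomer of 12. The closest known reactions are the Mg(OMe)2-mediated Claisen cyclisation of 6-(2-oxoalkyl)-4-hydroxy-2-pyranones and 3,5,7-triketo esters to acylphloroglucinols, and the cyclisation of 2-hydroxyaryl ynones and their secondary-amine adducts to flavones; their combination in one flask on such a chain is untested. The step needs Claisen over aldol folding (C2 onto C7 would give a resorcylate); magnesium chelation of the polyketide and the vinylogous-amide character of C7, which is no longer an electrophile, should secure this. It also needs flavone over aurone closure, which is secured because the enaminone offers the phenol only its β-carbon, whereas a free 2-hydroxyaryl ynone in basic alcohol can close 5-exo. Aromatisation and flavone formation are irreversible, while lactone re-closure and O-cyclisation of the open chain are reversible in methoxide. Ring A is symmetrical, so either ortho hydroxyl gives 16, and no stereocentre is formed.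

Step 8
Reactants: 16 lanaroflavone 7'',4'''-dimethyl ether
Product: 17 lanaroflavone
Conditions: BBr3 (10 equiv), CH2Cl2, −78 °C → rt; then H2O
Reagents that add atoms: none
Why: BBr3 cleavage of aryl methyl ethers (boron–oxygen adduct, then bromide attack at methyl); diaryl ethers and flavone cores are inert to it, and aqueous work-up hydrolyses the aryl borates.

## Compound list

1 | acacetin, 5,7-dihydroxy-2-(4-methoxyphenyl)chromen-4-one | O=c1cc(-c2ccc(OC)cc2)oc2cc(O)cc(O)c12 | starting material
2 | 5-hydroxy-7-methoxy-2-(4-methoxyphenyl)chromen-4-one | O=c1cc(-c2ccc(OC)cc2)oc2cc(OC)cc(O)c12 | intermediate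
3 | potassium 5-hydroxy-7-methoxy-2-(4-methoxyphenyl)-4-oxochromen-8-yl sulfate | [K+].O=c1cc(-c2ccc(OC)cc2)oc2c(OS(=O)(=O)[O-])c(OC)cc(O)c12 | intermediate
4 | 5,8-dihydroxy-7-methoxy-2-(4-methoxyphenyl)chromen-4-one | O=c1cc(-c2ccc(OC)cc2)oc2c(O)c(OC)cc(O)c12 | intermediate
5 | 1,4-diiodobenzene | Ic1ccc(I)cc1 | starting material
6 | 5-hydroxy-8-(4-iodophenoxy)-7-methoxy-2-(4-methoxyphenyl)chromen-4-one | O=c1cc(-c2ccc(OC)cc2)oc2c(Oc3ccc(I)cc3)c(OC)cc(O)c12 | intermediate
7 | triacetic acid lactone, 4-hydroxy-6-methylpyran-2-one | Cc1cc(O)cc(=O)o1 | starting material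
8 | 3-(trimethylsilyl)prop-2-ynal | C[Si](C)(C)C#CC=O | starting material
9 | rac-4-hydroxy-6-[2-hydroxy-4-(trimethylsilyl)but-3-ynyl]pyran-2-one | C[Si](C)(C)C#CC(O)Cc1cc(O)cc(=O)o1 | intermediate
10 | rac-4-hydroxy-6-(2-hydroxybut-3-ynyl)pyran-2-one | C#CC(O)Cc1cc(O)cc(=O)o1 | intermediate
11 | rac-4-hydroxy-6-[2-hydroxy-4-(4-{[5-hydroxy-7-methoxy-2-(4-methoxyphenyl)-4-oxochromen-8-yl]oxy}phenyl)but-3-ynyl]pyran-2-one | O=c1cc(O)cc(CC(O)C#Cc2ccc(Oc3c(OC)cc(O)c4c(=O)cc(-c5ccc(OC)cc5)oc34)cc2)o1 | intermediate
12 | 4-hydroxy-6-[4-(4-{[5-hydroxy-7-methoxy-2-(4-methoxyphenyl)-4-oxochromen-8-yl]oxy}phenyl)-2-oxobut-3-ynyl]pyran-2-one | O=c1cc(O)cc(CC(=O)C#Cc2ccc(Oc3c(OC)cc(O)c4c(=O)cc(-c5ccc(OC)cc5)oc34)cc2)o1 | intermediate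
13 | 6-[(3E)-4-(diethylamino)-4-(4-{[5-hydroxy-7-methoxy-2-(4-methoxyphenyl)-4-oxochromen-8-yl]oxy}phenyl)-2-oxobut-3-enyl]-4-hydroxypyran-2-one (E expected, inconsequential) | O=c1cc(O)cc(CC(=O)/C=C(/N(CC)CC)c2ccc(Oc3c(OC)cc(O)c4c(=O)cc(-c5ccc(OC)cc5)oc34)cc2)o1 | intermediate
14 | methyl (8E)-9-(diethylamino)-9-(4-{[5-hydroxy-7-methoxy-2-(4-methoxyphenyl)-4-oxochromen-8-yl]oxy}phenyl)-3,5,7-trioxonon-8-enoate | COC(=O)CC(=O)CC(=O)CC(=O)/C=C(/N(CC)CC)c1ccc(Oc2c(OC)cc(O)c3c(=O)cc(-c4ccc(OC)cc4)oc23)cc1 | intermediate
15 | (2E)-3-(diethylamino)-3-(4-{[5-hydroxy-7-methoxy-2-(4-methoxyphenyl)-4-oxochromen-8-yl]oxy}phenyl)-1-(2,4,6-trihydroxyphenyl)prop-2-en-1-one | O=C(/C=C(/N(CC)CC)c1ccc(Oc2c(OC)cc(O)c3c(=O)cc(-c4ccc(OC)cc4)oc23)cc1)c1c(O)cc(O)cc1O | intermediate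
16 | lanaroflavone 7'',4'''-dimethyl ether, 5,7-dihydroxy-2-(4-{[5-hydroxy-7-methoxy-2-(4-methoxyphenyl)-4-oxochromen-8-yl]oxy}phenyl)chromen-4-one | O=c1cc(-c2ccc(Oc3c(OC)cc(O)c4c(=O)cc(-c5ccc(OC)cc5)oc34)cc2)oc2cc(O)cc(O)c12 | intermediate
17 | lanaroflavone, 5,7-dihydroxy-2-(4-{[5,7-dihydroxy-2-(4-hydroxyphenyl)-4-oxochromen-8-yl]oxy}phenyl)chromen-4-one | O=c1cc(-c2ccc(Oc3c(O)cc(O)c4c(=O)cc(-c5ccc(O)cc5)oc34)cc2)oc2cc(O)cc(O)c12 | target

## Step count and risks

Total: 8 steps. Longest linear sequence: 7 steps (1 → 2 → 4 → 6 → 11 → 12 → 16 → 17); step 4 makes the side fragment.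

**Step 7 (key step, proposed new method).** Most likely to go wrong: the pyranone enolate may resist opening by methoxide; the open-chain chelate may fragment by retro-Claisen methanolysis; deprotonation at C6 may be slowed by the vinylogous amide, so that ring A closes sluggishly; and the C5 enol oxygen may close onto the enaminone carbon to give a 4-pyranone instead of ring A.

Fallback (known chemistry, from 4, returning at 17): unit 1 would be built by the classical chalcone route. SNAr of the 8-phenoxide of 4 on 4-fluorobenzaldehyde (K2CO3, DMF, 90 °C, argon) should give 4-{[5-hydroxy-7-methoxy-2-(4-methoxyphenyl)-4-oxochromen-8-yl]oxy}benzaldehyde F1. Claisen–Schmidt condensation of F1 with commercial 2'-hydroxy-4',6'-dimethoxyacetophenone (KOH, EtOH, rt) should give the 2'-hydroxychalcone F2. Oxidative cyclisation with catalytic I2 in DMSO at 130 °C should give lanaroflavone 5,7,7'',4'''-tetramethyl ether F3, and BBr3 in CH2Cl2 would cleave all four methyl ethers to 17.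

**Step 3.** Most likely to go wrong: oxidation of the hydroquinone ring to the quinone by traces of oxygen in the presence of CuI; slow coupling at the di-ortho-substituted oxygen; a second coupling at the remaining iodide.

Fallback (from 4, returning at 6): SNAr on 1-fluoro-4-nitrobenzene (K2CO3, DMF, 80 °C, argon) should give 5-hydroxy-7-methoxy-2-(4-methoxyphenyl)-8-(4-nitrophenoxy)chromen-4-one F4. Reduction (Fe, NH4Cl, EtOH/H2O, 70 °C) should give 8-(4-aminophenoxy)-5-hydroxy-7-methoxy-2-(4-methoxyphenyl)chromen-4-one F5, and diazotisation–iodination (NaNO2, p-TsOH, KI, MeCN/H2O, rt) then leads to 6.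

**Step 6.** Most likely to go wrong: retention of the acidic pyranone on the oxidant surface, and loss of ynone 12 through conjugate addition of its own enolic groups during isolation.

Fallback (from 6, returning at 12, no oxidation): Sonogashira coupling of 6 with N-methoxy-N-methylprop-2-ynamide (Pd(PPh3)2Cl2, CuI, K2CO3, THF, rt) should give N-methoxy-N-methyl-3-(4-{[5-hydroxy-7-methoxy-2-(4-methoxyphenyl)-4-oxochromen-8-yl]oxy}phenyl)prop-2-ynamide F6. Adding F6 to an excess of the dianion of 7 (LiN(iPr)2, THF, −78 °C; the first equivalent is spent on the 5-OH) gives a chelated adduct that should release 12 on acidic work-up.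

**Step 2.** Most likely to go wrong: low conversion and over-oxidation to dark polymeric material, both typical of persulfate oxidations, and some attack at C6.

Fallback (from 2, returning at 4): methylation of the chelated 5-OH (Me2SO4, K2CO3, acetone, reflux) should give 5,7-dimethoxy-2-(4-methoxyphenyl)chromen-4-one F7. Electrophilic iodination (I2, CF3CO2Ag, CH2Cl2), which in 5,7-dimethoxyflavones goes to C8, should give 8-iodo-5,7-dimethoxy-2-(4-methoxyphenyl)chromen-4-one F8. Miyaura borylation (B2pin2, Pd(dppf)Cl2, KOAc, dioxane, 90 °C) should give the 8-pinacolboronate F9, and oxidation (NaBO3·4H2O, THF/H2O) 8-hydroxy-5,7-dimethoxy-2-(4-methoxyphenyl)chromen-4-one F10. Chelation-controlled cleavage of the 5-methyl ether (BCl3, CH2Cl2, 0 °C) then gives 4.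

## Further compounds

F1 | step 7 | 4-{[5-hydroxy-7-methoxy-2-(4-methoxyphenyl)-4-oxochromen-8-yl]oxy}benzaldehyde | O=Cc1ccc(Oc2c(OC)cc(O)c3c(=O)cc(-c4ccc(OC)cc4)oc23)cc1
F2 | step 7 | (2E)-1-(2-hydroxy-4,6-dimethoxyphenyl)-3-(4-{[5-hydroxy-7-methoxy-2-(4-methoxyphenyl)-4-oxochromen-8-yl]oxy}phenyl)prop-2-en-1-one | COc1cc(O)c(C(=O)/C=C/c2ccc(Oc3c(OC)cc(O)c4c(=O)cc(-c5ccc(OC)cc5)oc34)cc2)c(OC)c1
F3 | step 7 | lanaroflavone 5,7,7'',4'''-tetramethyl ether | O=c1cc(-c2ccc(Oc3c(OC)cc(O)c4c(=O)cc(-c5ccc(OC)cc5)oc34)cc2)oc2cc(OC)cc(OC)c12
F4 | step 3 | 5-hydroxy-7-methoxy-2-(4-methoxyphenyl)-8-(4-nitrophenoxy)chromen-4-one | O=c1cc(-c2ccc(OC)cc2)oc2c(Oc3ccc([N+](=O)[O-])cc3)c(OC)cc(O)c12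
F5 | step 3 | 8-(4-aminophenoxy)-5-hydroxy-7-methoxy-2-(4-methoxyphenyl)chromen-4-one | O=c1cc(-c2ccc(OC)cc2)oc2c(Oc3ccc(N)cc3)c(OC)cc(O)c12
F6 | step 6 | N-methoxy-N-methyl-3-(4-{[5-hydroxy-7-methoxy-2-(4-methoxyphenyl)-4-oxochromen-8-yl]oxy}phenyl)prop-2-ynamide | CON(C)C(=O)C#Cc1ccc(Oc2c(OC)cc(O)c3c(=O)cc(-c4ccc(OC)cc4)oc23)cc1
F7 | step 2 | 5,7-dimethoxy-2-(4-methoxyphenyl)chromen-4-one | O=c1cc(-c2ccc(OC)cc2)oc2cc(OC)cc(OC)c12
F8 | step 2 | 8-iodo-5,7-dimethoxy-2-(4-methoxyphenyl)chromen-4-one | O=c1cc(-c2ccc(OC)cc2)oc2c(I)c(OC)cc(OC)c12
F9 | step 2 | 5,7-dimethoxy-2-(4-methoxyphenyl)-8-(4,4,5,5-tetramethyl-1,3,2-dioxaborolan-2-yl)chromen-4-one | O=c1cc(-c2ccc(OC)cc2)oc2c(B3OC(C)(C)C(C)(C)O3)c(OC)cc(OC)c12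
F10 | step 2 | 8-hydroxy-5,7-dimethoxy-2-(4-methoxyphenyl)chromen-4-one | O=c1cc(-c2ccc(OC)cc2)oc2c(O)c(OC)cc(OC)c12
A1 | alternative 1 | methyl coumalate | COC(=O)c1ccc(=O)oc1
A2 | alternative 1 | 2-(ethynyloxy)-1,3,5-trimethoxybenzene | C#COc1c(OC)cc(OC)cc1OC
A3 | alternative 1 | methyl 4-(2,4,6-trimethoxyphenoxy)benzoate | COC(=O)c1ccc(Oc2c(OC)cc(OC)cc2OC)cc1
A4 | alternative 2 | rac-methyl 4-[(2-ethoxy-4-oxocyclobut-2-en-1-yl)oxy]benzoate | CCOC1=CC(=O)C1Oc1ccc(C(=O)OC)cc1
A5 | alternative 2 | ethoxyacetylene | CCOC#C
A6 | alternative 2 | methyl 4-(2,4-diethoxy-6-hydroxyphenoxy)benzoate | COC(=O)c1ccc(Oc2c(O)cc(OCC)cc2OCC)cc1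
A7 | alternative 3 | methyl 4-(2-hydroxy-3-iodo-4,6-dimethoxyphenoxy)benzoate | COC(=O)c1ccc(Oc2c(OC)cc(OC)c(I)c2O)cc1
A8 | alternative 3 | 4-ethynylanisole | C#Cc1ccc(OC)cc1
A9 | alternative 3 | methyl 4-{[5,7-dimethoxy-2-(4-methoxyphenyl)-4-oxochromen-8-yl]oxy}benzoate | COC(=O)c1ccc(Oc2c(OC)cc(OC)c3c(=O)cc(-c4ccc(OC)cc4)oc23)cc1
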